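The earlier runs and the new flask stem from a simulated flask from invented constants, noise included.

The ratio of the substrate charged in the dawn run to that in the dusk run is 12.2, and I began from it, as these two runs were what I had for judging a change of charge. The new flasks differ from each other in c(substrate) alone.

common to all: gas 8.6 mM (held)
- dusk: substrate 0.018 M; run made earlier
- dawn: substrate 0.22 M; run made earlier
- violet: substrate 0.15 M; time 40 min
- amber: substrate 0.030 M; time 40 min
- green: substrate 0.050 M; time 40 min
- red: substrate 0.080 M; time 40 min
- blue: substrate 0.025 M; time 40 min
- ochre: substrate 0.015 M; time 40 min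

| run | time / min | mono adduct / % |
|---|---|---|
| dusk | 1.33 | 1.4 |
| dusk | 4.00 | 7.6 |
| dusk | 8.00 | 18.1 |
| dusk | 10.0 | 21.3 |
| dusk | 15.0 | 30.1 |
| dusk | 20.0 | 36.3 |
| dawn | 1.50 | 0.8 |
| dawn | 2.50 | 0 |
| dawn | 4.00 | 0.4 |
| dawn | 8.00 | 0 |
| dawn | 12.0 | 0.5 |
| dawn | 20.0 | 0 |

(scatter of a reading: 0.5 percentage points)

* all flasks from highest to lowest amount of mono adduct, in percent of the substrate charged, at 40 min (violet / amber / green / red / blue / ochre)
* the amount of mono adduct, in percent of the substrate charged of the flask you put first, at 40 min
* the amount of mono adduct, in percent of the substrate charged of the flask you put last, at 40 min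

- at the start none of the gas is in solution

With c(gas) held at 8.6 mM, the bench rule is pseudo-first-order: the percent at a given time should not depend on the charge. So dawn should have shown at 20.0 min the 36.3% of dusk, yet it read 0%, and its largest reading was 0.8%. The next rule I tried shares a fixed amount of mono adduct over the charge, which divides the dusk reading by the ratio. That gives 2.97%, still more than that largest dawn reading, so the fall is steeper than the ratio itself.

I therefore defined the steepness, the power of the charge ratio by which the percent falls. For what dawn can hide I took its 0.5% at 12.0 min, a figure equal to the scatter of 0.5 percentage points. This gave a steepness of 1.71, a reading that carries that scatter. Dusk was still climbing at its last readings, from 30.1% at 15.0 min to 36.3% at 20.0 min, so carrying a figure built on that last reading over to 40 min was an assumption of mine and not something the runs showed. On that assumption I ranked the flasks by charge. Violet, with the highest charge, came to 0.963%. Ochre, with the lowest, came to 49.6%, but I held that loosely, as its charge lies below the dusk charge, outside the span that gave the steepness.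

The forecast gave ochre > blue > amber > green > red > violet, with 52% first and 1% last, on the ground that “substrate strongly inhibits the reaction, with the percent rate falling roughly as 1/S² or steeper”.

The flasks gave ochre > blue > amber > green > red > violet, with 39.3% in ochre and 1.34% in violet.

    coupling partner + mono adduct → bis adduct (k = 0.0740 M⁻¹ s⁻¹)
    coupling partner + bis adduct ⇌ triple product (K = 530 M⁻¹, k = 0.340 M⁻¹ s⁻¹)
    gas ⇌ coupling partner, rate k3*(csat - [coupling partner]) (kL = 0.00160 s⁻¹)
    substrate + mono adduct → side product (k = 0.0710 M⁻¹ s⁻¹)
    substrate + coupling partner → mono adduct (k = 0.490 M⁻¹ s⁻¹)

Ochre stood below my figure and the forecast's, with 1.3% of its substrate left and 10.3% of bis adduct at 40.0 min. In violet the steepness had given 0.963% against the 1.34% found. For the neighbour of violet charged with 0.26 M, the same steepness from dusk gives 0.376%, and that flask holds 0.369% of mono adduct at 40.0 min.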